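## The problem

The target is a flavonol with no stereocentres, so the difficulty lies entirely in substitution pattern and functional group differentiation. Ring A is hexasubstituted: C5 and C7 carry hydroxyls, C6 and C8 carry methyls, C8a carries the ring oxygen and C4a the C4 carbonyl. No position is free, so placing the methyls or the acyl group by substitution on a phloroglucinol would meet over-alkylation, dearomatization and crowding. Ring B carries one methyl ether at C4' between two free phenols, so that methyl must be present from the start and every temporary group must come off without touching it; Lewis-acid dealkylation is therefore excluded. The C3 oxygen of ring C is best carried through the synthesis in a 2-alkoxy-1,3-diketone, since late oxidation of an electron-rich, crowded flavone is unattractive. The C-methylated phloroglucinol ring is easily oxidized by air in base, and the only stereogenic carbon met on the way (C3 of the open intermediates) is enolizable and disappears when ring C aromatizes. The enabling feature is that C8a, C8, C7, C6, C5 and C4a, read in this order, are a carboxyl carbon, a methyl-bearing carbon, a carbonyl carbon, a methyl-bearing carbon, a carbonyl carbon and a methylene next to the C4 ketone. This is a folded poly-β-carbonyl chain, which a 4-hydroxy-3,5-dimethyl-2-pyranone stores at the correct oxidation level. Ring A is also symmetric about the C4a–C7 axis, so either flanking phenol can later close ring C.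

## Retrosynthesis

Flavonoid numbering (O1, C2–C4, C4a, C5–C8, C8a, primed numbers for ring B) is used for the corresponding atoms of all intermediates.

**13 to 12.** The three O–benzyl bonds at O3, O3' and O5' are cut. Hydrogenolysis is the one deprotection that distinguishes these ethers from the C4' methyl ether, which boron halides would attack first because it sits between two oxygens. The precursor 12 is the complete, fully aromatic skeleton, and the forward step has to do no more than remove benzyl groups.

**12 to 10.** The O1–C2 bond is cut, opening ring C to the 2-benzyloxy-1,3-diketone 10. This is the classical last bond of a flavone synthesis and needs only acid. Cutting O1–C8a instead would demand a C–O bond to an arene carbon. The forward closure has no regiochemical issue, because the two phenols flanking the acyl group of 10 are equivalent and only attack at the C2 ketone gives a six-membered ring.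

**10 to 8 (through 9).** The C4a–C8a bond of ring A is cut, which turns the hexasubstituted arene into the open tetraoxo ester 9, and 9 is stored as the 2-pyranone 8. Against acylation or methylation of a preformed phloroglucinol, this cut puts every ring A substituent in place on sp3 or carbonyl carbons before the ring exists. The forward step must open the lactone and direct the chain to Claisen rather than aldol closure. The methyls at C6 and C8 and the benzyloxy group at C3 help here, because each possible aldol donor carbon becomes quaternary on reaction and cannot lead to an arene.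

**8 to 5 and 7.** The C2–C3 bond is cut, giving the pyranone ketone 5 and the ring B ester 7. The neighbouring option is to bring C2–C4 as one unit, an aldol-derived silyloxy amide acylating the pyranone at C4a. That costs a reduction, an oxidation, an aldol, a protection, an amide formation, a deprotection and a second oxidation. The cut at C2–C3 uses the ester oxidation state of ring B directly and needs one polyanion acylation. It asks that the trianion of 5 react at its terminal, benzyloxy-bearing carbon.

**5 to 3 and 4.** The C4–C4a bond is cut, leading to the trimethylpyranone 3 and the glycolate ester 4. The 6-methyl of 3 is the only carbon acid conjugated to the lactone carbonyl once the 4-hydroxyl is deprotonated, so the dianion is formed at one site only.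

**3 to 2 to 1.** The lactone C8a–O bond and then the C5–C6 bond are cut, leading to the β-keto ester 1 and an acetyl donor whose methyl becomes C4a. Both forward steps are standard: γ-acylation of a β-keto ester dianion and base-induced lactonization.

**7 to 6.** The two O–benzyl bonds of ring B are cut, leading to the methyl ester 6, which already has the C4' methyl ether in place.

## Roads not taken

**Alternative 1:** Ring C would be assembled from two complete halves by cutting O1–C8a, C4–C4a and O1–C2. An aryne generated from the silylaryl triflate A2 (triple bond C4a–C8a) would insert into the carboxyl C–O bond of the arylpropiolic acid A3, and the resulting phenoxide would add to the ynone to give the flavone A1. The merit is convergence: three bonds and ring C in one operation. The alkoxy group at C5 directs the carboxylate oxygen to C8a, which is the right sense. The weak points are specific to this target. A2 is a pentasubstituted arene that still has to be made from a C-methylated phloroglucinol, with one of two equivalent oxygens singled out as the triflate and a silyl group placed beside it. C8a is flanked by the C8 methyl. A1 lacks the C3 oxygen, so a further oxidation of a crowded flavone is needed before deprotection. This road is more convergent than the chosen one. The chosen plan offsets that by carrying the C3 oxygen from a commercial glycolate, making ring A without any arene substitution, and needing no desymmetrization.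

**Alternative 2:** Ring A would be annulated onto a preformed ring C by cutting C5–C6, C7–C8 and C4a–C5. Wolff rearrangement of the pyranonyl diazo ketone A5 would give a vinylketene that combines with the siloxypropyne A6 through cycloaddition, ring opening and electrocyclization to the chromenone A4. The merit is complete regiocontrol of a hexasubstituted ring, and it delivers the C5 hydroxyl free and the C7 oxygen silylated. If these two oxygens had to be differentiated, this would be the better plan. Here they are both free in the target, so the advantage is not used. The weak points are the multi-step preparation of A5 (a 6-acyl-3-alkoxy-2-aryl-4-pyranone plus a diazo transfer), irradiation of a diazo ketone attached to a photoactive 4-pyranone, and an electrocyclization that has to engage the C4a=C8a bond of an electron-poor heterocycle. The chosen plan needs no diazo compound and no photochemistry.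

**Alternative 3:** Ring C would be closed by cutting O1–C8a at an unfunctionalized arene carbon. Anodic two-electron oxidation of the enolized diketone A8 would join the C2 enol oxygen to C8a–H and give the perbenzylated flavonol A7. The merit is a simple substrate: A8 comes from a resorcinol-type ketone by standard acylation, needs no polyanion chemistry and no third phenol on ring A, and in that respect is easier to make than 8. The weak points are electronic. C8a is meta to both ring A alkoxy groups and ortho to the acyl group, so it is the least suited position for C–O bond formation. The other ortho carbon, C5, bears a benzyloxy group and invites ipso attack with loss of benzyl, which would give a 5-deoxy isomer. The C-methyl groups and five benzyl ethers are also oxidizable at the anode. The chosen plan offsets the longer precursor with a ring closure that has direct precedent and only a polar, chelation-controlled selectivity to meet.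

Key step: step 6

Assumption: compounds 2, 8, 9, 10 and 11 contain only enolizable stereocentres that vanish later, so they are handled as mixtures of stereoisomers and enol tautomers and drawn without configuration.

## Route

Step 1
Reactants: 1 ethyl 2-methyl-3-oxopentanoate (racemic)
Product: 2 ethyl 2,4-dimethyl-3,5-dioxohexanoate (diastereomer and tautomer mixture)
Conditions: LiN(i-Pr)2 (2.2 equiv), THF, −78 to 0 °C; MeC(O)N(OMe)Me, −78 °C to rt; aq. HCl
Reagents that add atoms: N-methoxy-N-methylacetamide, CC(=O)N(C)OC
Why: Claisen-type γ-acylation of a β-keto ester dianion; the second deprotonation occurs at C4 and this more reactive carbanion attacks the Weinreb amide, whose chelated tetrahedral adduct survives until work-up and so prevents over-addition and proton transfer from the product.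

Step 2
Reactants: 2 ethyl 2,4-dimethyl-3,5-dioxohexanoate
Product: 3 4-hydroxy-3,5,6-trimethyl-2H-pyran-2-one
Conditions: DBU, toluene, reflux; aq. HCl work-up
Reagents that add atoms: none
Why: Base-induced lactonization of a 3,5-dioxo ester; the C5 enolate oxygen attacks the ester carbonyl, ethanol is expelled and the product settles as the stable 4-hydroxy-2-pyranone tautomer.

Step 3
Reactants: 3 4-hydroxy-3,5,6-trimethyl-2H-pyran-2-one; 4 methyl 2-(benzyloxy)acetate
Product: 5 6-[3-(benzyloxy)-2-oxopropyl]-4-hydroxy-3,5-dimethyl-2H-pyran-2-one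
Conditions: 3 (2.2 equiv), LiN(i-Pr)2 (4.5 equiv), THF–DMPU, −78 to −20 °C; 4 (1 equiv), −78 to 0 °C; 1 M HCl
Reagents that add atoms: none
Why: Claisen acylation of a 4-hydroxy-6-methyl-2-pyranone dianion; after the hydroxyl, only the 6-methyl is conjugated to the lactone carbonyl, and its carbanion attacks the activated α-alkoxy ester, while the second equivalent of dianion takes up the acidic methylene proton of the product.

Step 4
Reactants: 6 methyl 3,5-dihydroxy-4-methoxybenzoate
Product: 7 methyl 3,5-bis(benzyloxy)-4-methoxybenzoate
Conditions: BnBr, K2CO3, DMF, 60 °C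
Reagents that add atoms: benzyl bromide, BrCc1ccccc1
Why: Williamson ether synthesis on two equivalent phenols; the ester and the methyl ether are inert.

Step 5
Reactants: 5 6-[3-(benzyloxy)-2-oxopropyl]-4-hydroxy-3,5-dimethyl-2H-pyran-2-one; 7 methyl 3,5-bis(benzyloxy)-4-methoxybenzoate
Product: 8 6-{3-(benzyloxy)-4-[3,5-bis(benzyloxy)-4-methoxyphenyl]-2,4-dioxobutyl}-4-hydroxy-3,5-dimethyl-2H-pyran-2-one (racemic)
Conditions: LiN(i-Pr)2 (4.2 equiv), THF–DMPU, −78 to 0 °C; 7 (1.1 equiv), 0 °C to rt; cold 1 M HCl
Reagents that add atoms: none
Why: Terminal Claisen acylation of a β-dicarbonyl polyanion; the trianion of 5 (hydroxyl, C4a methylene, C3 methylene) reacts at the last-formed, least stabilized carbanion C3 with the non-enolizable aroyl ester, and the fourth equivalent of amide deprotonates the new tricarbonyl unit and shields it from further attack. The C3 stereocentre is formed racemic and is enolizable.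

Step 6
Reactants: 8 6-{3-(benzyloxy)-4-[3,5-bis(benzyloxy)-4-methoxyphenyl]-2,4-dioxobutyl}-4-hydroxy-3,5-dimethyl-2H-pyran-2-one
Product: 10 2-(benzyloxy)-1-[3,5-bis(benzyloxy)-4-methoxyphenyl]-3-(2,4,6-trihydroxy-3,5-dimethylphenyl)propane-1,3-dione (racemic), via open-chain methyl tetraoxononanoate magnesium chelate 9 (not isolated)
Conditions: Mg(OMe)2 (8 equiv), MeOH, reflux, Ar; then cold 1 M HCl
Reagents that add atoms: none
Why: Methoxide, delivered within a magnesium complex, adds to the lactone carbonyl C8a of 8 and opens the ring to the methyl tetraoxo ester 9, which is held as magnesium chelates of its 1,3-dicarbonyl units. The C4a methylene between the C4 and C5 carbonyls is deprotonated and attacks the C8a ester carbonyl; loss of methoxide forms C4a–C8a, and the resulting 2-acylcyclohexane-1,3,5-trione enolizes to the aromatic ring A of 10. The closest known reaction type is the Mg(OMe)2 Claisen recyclization of 6-(2-oxoalkyl)-4-hydroxy-2-pyranones to acylphloroglucinols. Ring A closes in the 6-(enolendo)-exo-trig mode. No stereocentre is created, and C3 stays racemic and enolizable. The selectivity required is Claisen over aldol closure: magnesium chelation tempers enolate attack on ketones and holds C4a near the ester, and in addition each carbon that could act as the donor in a six-membered aldol closure (C8, C6 or C3) becomes quaternary on reaction, so such adducts cannot dehydrate to an arene and revert, whereas the Claisen product is removed irreversibly as an aromatic phenoxide. The enolizable C3–H keeps the C2/C4 diketone as an enolate chelate, which protects the aroyl group from cleavage by methoxide. Argon protects the electron-rich product from oxidation in the basic medium.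

Step 7
Reactants: 10 2-(benzyloxy)-1-[3,5-bis(benzyloxy)-4-methoxyphenyl]-3-(2,4,6-trihydroxy-3,5-dimethylphenyl)propane-1,3-dione
Product: 12 3-(benzyloxy)-2-[3,5-bis(benzyloxy)-4-methoxyphenyl]-5,7-dihydroxy-6,8-dimethyl-4H-chromen-4-one, via 2-hydroxyflavanone hemiketal 11 (not isolated)
Conditions: p-TsOH·H2O (0.2 equiv), toluene, 90 °C
Reagents that add atoms: none
Why: Acid-catalysed cyclodehydration of an o-hydroxyaryl 1,3-diketone, the closing step of Baker–Venkataraman flavone syntheses; a flanking phenol adds to the C2 ketone to give hemiketal 11 and loss of water gives the 4-pyranone. The two flanking phenols are equivalent by the symmetry of ring A, and ring A has no free carbon that a benzyl cation could attack.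

Step 8
Reactants: 12 3-(benzyloxy)-2-[3,5-bis(benzyloxy)-4-methoxyphenyl]-5,7-dihydroxy-6,8-dimethyl-4H-chromen-4-one
Product: 13 6,8-di-C-methylmyricetin 4'-methyl ether, 2-(3,5-dihydroxy-4-methoxyphenyl)-3,5,7-trihydroxy-6,8-dimethyl-4H-chromen-4-one
Conditions: H2 (1 atm), 10% Pd/C, EtOAc–MeOH, rt
Reagents that add atoms: none
Why: Catalytic hydrogenolysis of the three benzyl ethers; the aryl methyl ether and the aromatic 4-pyranone are not reduced under these conditions.

## Compound list

1 | ethyl 2-methyl-3-oxopentanoate (racemic) | CCC(=O)C(C)C(=O)OCC | starting material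
2 | ethyl 2,4-dimethyl-3,5-dioxohexanoate (diastereomer and tautomer mixture) | CCOC(=O)C(C)C(=O)C(C)C(C)=O | intermediate
3 | 4-hydroxy-3,5,6-trimethyl-2H-pyran-2-one | Cc1oc(=O)c(C)c(O)c1C | intermediate
4 | methyl 2-(benzyloxy)acetate | COC(=O)COCc1ccccc1 | starting material
5 | 6-[3-(benzyloxy)-2-oxopropyl]-4-hydroxy-3,5-dimethyl-2H-pyran-2-one | Cc1c(O)c(C)c(CC(=O)COCc2ccccc2)oc1=O | intermediate
6 | methyl 3,5-dihydroxy-4-methoxybenzoate | COC(=O)c1cc(O)c(OC)c(O)c1 | starting material
7 | methyl 3,5-bis(benzyloxy)-4-methoxybenzoate | COC(=O)c1cc(OCc2ccccc2)c(OC)c(OCc2ccccc2)c1 | intermediate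
8 | 6-{3-(benzyloxy)-4-[3,5-bis(benzyloxy)-4-methoxyphenyl]-2,4-dioxobutyl}-4-hydroxy-3,5-dimethyl-2H-pyran-2-one (racemic) | Cc1c(O)c(C)c(CC(=O)C(OCc2ccccc2)C(=O)c2cc(OCc3ccccc3)c(OC)c(OCc3ccccc3)c2)oc1=O | intermediate
9 | methyl 8-(benzyloxy)-9-[3,5-bis(benzyloxy)-4-methoxyphenyl]-2,4-dimethyl-3,5,7,9-tetraoxononanoate (as magnesium chelate, stereoisomer and tautomer mixture) | COC(=O)C(C)C(=O)C(C)C(=O)CC(=O)C(OCc1ccccc1)C(=O)c1cc(OCc2ccccc2)c(OC)c(OCc2ccccc2)c1 | intermediate (not isolated)
10 | 2-(benzyloxy)-1-[3,5-bis(benzyloxy)-4-methoxyphenyl]-3-(2,4,6-trihydroxy-3,5-dimethylphenyl)propane-1,3-dione (racemic) | COc1c(OCc2ccccc2)cc(C(=O)C(OCc2ccccc2)C(=O)c2c(O)c(C)c(O)c(C)c2O)cc1OCc1ccccc1 | intermediate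
11 | 3-(benzyloxy)-2-[3,5-bis(benzyloxy)-4-methoxyphenyl]-2,5,7-trihydroxy-6,8-dimethyl-2,3-dihydro-4H-chromen-4-one (diastereomer mixture) | COc1c(OCc2ccccc2)cc(C2(O)Oc3c(C)c(O)c(C)c(O)c3C(=O)C2OCc2ccccc2)cc1OCc1ccccc1 | intermediate (not isolated)
12 | 3-(benzyloxy)-2-[3,5-bis(benzyloxy)-4-methoxyphenyl]-5,7-dihydroxy-6,8-dimethyl-4H-chromen-4-one | COc1c(OCc2ccccc2)cc(-c2oc3c(C)c(O)c(C)c(O)c3c(=O)c2OCc2ccccc2)cc1OCc1ccccc1 | intermediate
13 | 6,8-di-C-methylmyricetin 4'-methyl ether | COc1c(O)cc(-c2oc3c(C)c(O)c(C)c(O)c3c(=O)c2O)cc1O | target

## Step count and least certain steps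

Total: 8 steps. Longest linear sequence: 7 steps (steps 1, 2, 3, 5, 6, 7, 8); step 4 is a one-step branch.

**Step 6 (key step).** Three things are most likely to go wrong:
- Lactone opening may be slow, because the 4-oxido-3,5-dimethylpyranone anion is a weak and hindered electrophile, so starting material could persist.
- Methoxide may cleave the aroyl group by retro-Claisen reaction.
- Any chain that has not closed may cyclize through oxygen to a 4-pyranone on acidification.

Fallback, from 5 and 7 back to the route at 12: the same Mg(OMe)2 recyclization is run on the simpler pyranone 5, the exact precedent class, to give 2-(benzyloxy)-1-(2,4,6-trihydroxy-3,5-dimethylphenyl)ethan-1-one F1. Ester 7 is saponified (LiOH, aqueous THF) to 3,5-bis(benzyloxy)-4-methoxybenzoic acid F2, which DCC converts into 3,5-bis(benzyloxy)-4-methoxybenzoic anhydride F3. Allan–Robinson condensation of F1 with F3 (Et3N, about 150 °C) forms C2–C3 and ring C and gives the O-aroylated flavone 3-(benzyloxy)-2-[3,5-bis(benzyloxy)-4-methoxyphenyl]-6,8-dimethyl-4-oxo-4H-chromene-5,7-diyl bis[3,5-bis(benzyloxy)-4-methoxybenzoate] F4. This is drawn as the diester; partly acylated material converges in the next operation. KOH in aqueous methanol removes the aryl esters and gives 12. Ring A is still built by the C4a–C8a Claisen closure, but ring B is attached afterwards.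

**Step 5.** The third deprotonation may be incomplete. The secondary, benzyloxy-bearing carbanion may attack the electron-rich benzoate slowly. On warming, the benzyl group may shift from oxygen to carbon in the α-benzyloxy carbanion.

Fallback, from 7, 4 and 3 back to the route at 8: ester 7 is reduced (LiAlH4, THF) to [3,5-bis(benzyloxy)-4-methoxyphenyl]methanol F5 and oxidized (MnO2, CH2Cl2) to 3,5-bis(benzyloxy)-4-methoxybenzaldehyde F6. Aldol addition of the lithium enolate of 4 (LiN(i-Pr)2, THF, −78 °C) gives methyl 2-(benzyloxy)-3-[3,5-bis(benzyloxy)-4-methoxyphenyl]-3-hydroxypropanoate F7 as a diastereomer mixture, which does not matter. Silylation (TBSOTf, 2,6-lutidine) gives methyl 2-(benzyloxy)-3-[3,5-bis(benzyloxy)-4-methoxyphenyl]-3-[(tert-butyldimethylsilyl)oxy]propanoate F8. Aminolysis (MeNH(OMe)·HCl, i-PrMgCl, THF, −20 °C) gives 2-(benzyloxy)-3-[3,5-bis(benzyloxy)-4-methoxyphenyl]-3-[(tert-butyldimethylsilyl)oxy]-N-methoxy-N-methylpropanamide F9. The dianion of 3 is acylated by F9 to give 6-{3-(benzyloxy)-4-[3,5-bis(benzyloxy)-4-methoxyphenyl]-4-[(tert-butyldimethylsilyl)oxy]-2-oxobutyl}-4-hydroxy-3,5-dimethyl-2H-pyran-2-one F10. HF·pyridine frees 6-{3-(benzyloxy)-4-[3,5-bis(benzyloxy)-4-methoxyphenyl]-4-hydroxy-2-oxobutyl}-4-hydroxy-3,5-dimethyl-2H-pyran-2-one F11, and Dess–Martin oxidation gives 8. Here C4–C4a is formed last and no trianion is needed, at the cost of six further operations.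

**Step 3.** The carbanion may take a proton from the α-methylene of ester 4, after which the ester self-condenses and 3 is returned. The dilithio salt may also be poorly soluble.

Fallback, from 3 back to the route at 5: the dianion of 3 is added at −78 °C to commercial 2-(benzyloxy)acetaldehyde (O=CCOCc1ccccc1), an aldol addition that is faster than proton transfer, to give 6-[3-(benzyloxy)-2-hydroxypropyl]-4-hydroxy-3,5-dimethyl-2H-pyran-2-one F12 (racemic). Dess–Martin oxidation then gives 5.

**Step 7.** The acid may remove benzyl groups from the electron-rich ethers before dehydration of hemiketal 11 is complete, or the diketone may be cleaved on prolonged heating.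

Fallback, from 10 back to the route at 13: the order of the last two operations is reversed. Hydrogenolysis of 10 (H2, 10% Pd/C, EtOAc–MeOH) gives 1-(3,5-dihydroxy-4-methoxyphenyl)-2-hydroxy-3-(2,4,6-trihydroxy-3,5-dimethylphenyl)propane-1,3-dione F13, in equilibrium with its cyclic hemiketal. With no benzyl ether left to lose, this is dehydrated with dilute HCl in warm methanol to 13.

## Further compounds

F1 | step 6 | 2-(benzyloxy)-1-(2,4,6-trihydroxy-3,5-dimethylphenyl)ethan-1-one | Cc1c(O)c(C)c(O)c(C(=O)COCc2ccccc2)c1O
F2 | step 6 | 3,5-bis(benzyloxy)-4-methoxybenzoic acid | COc1c(OCc2ccccc2)cc(C(=O)O)cc1OCc1ccccc1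
F3 | step 6 | 3,5-bis(benzyloxy)-4-methoxybenzoic anhydride | COc1c(OCc2ccccc2)cc(C(=O)OC(=O)c2cc(OCc3ccccc3)c(OC)c(OCc3ccccc3)c2)cc1OCc1ccccc1
F4 | step 6 | 3-(benzyloxy)-2-[3,5-bis(benzyloxy)-4-methoxyphenyl]-6,8-dimethyl-4-oxo-4H-chromene-5,7-diyl bis[3,5-bis(benzyloxy)-4-methoxybenzoate] | COc1c(OCc2ccccc2)cc(-c2oc3c(C)c(OC(=O)c4cc(OCc5ccccc5)c(OC)c(OCc5ccccc5)c4)c(C)c(OC(=O)c4cc(OCc5ccccc5)c(OC)c(OCc5ccccc5)c4)c3c(=O)c2OCc2ccccc2)cc1OCc1ccccc1
F5 | step 5 | [3,5-bis(benzyloxy)-4-methoxyphenyl]methanol | COc1c(OCc2ccccc2)cc(CO)cc1OCc1ccccc1
F6 | step 5 | 3,5-bis(benzyloxy)-4-methoxybenzaldehyde | COc1c(OCc2ccccc2)cc(C=O)cc1OCc1ccccc1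
F7 | step 5 | methyl 2-(benzyloxy)-3-[3,5-bis(benzyloxy)-4-methoxyphenyl]-3-hydroxypropanoate (racemic diastereomer mixture) | COC(=O)C(OCc1ccccc1)C(O)c1cc(OCc2ccccc2)c(OC)c(OCc2ccccc2)c1
F8 | step 5 | methyl 2-(benzyloxy)-3-[3,5-bis(benzyloxy)-4-methoxyphenyl]-3-[(tert-butyldimethylsilyl)oxy]propanoate (racemic diastereomer mixture) | COC(=O)C(OCc1ccccc1)C(O[Si](C)(C)C(C)(C)C)c1cc(OCc2ccccc2)c(OC)c(OCc2ccccc2)c1
F9 | step 5 | 2-(benzyloxy)-3-[3,5-bis(benzyloxy)-4-methoxyphenyl]-3-[(tert-butyldimethylsilyl)oxy]-N-methoxy-N-methylpropanamide (racemic diastereomer mixture) | CON(C)C(=O)C(OCc1ccccc1)C(O[Si](C)(C)C(C)(C)C)c1cc(OCc2ccccc2)c(OC)c(OCc2ccccc2)c1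
F10 | step 5 | 6-{3-(benzyloxy)-4-[3,5-bis(benzyloxy)-4-methoxyphenyl]-4-[(tert-butyldimethylsilyl)oxy]-2-oxobutyl}-4-hydroxy-3,5-dimethyl-2H-pyran-2-one (racemic diastereomer mixture) | Cc1c(O)c(C)c(CC(=O)C(OCc2ccccc2)C(O[Si](C)(C)C(C)(C)C)c2cc(OCc3ccccc3)c(OC)c(OCc3ccccc3)c2)oc1=O
F11 | step 5 | 6-{3-(benzyloxy)-4-[3,5-bis(benzyloxy)-4-methoxyphenyl]-4-hydroxy-2-oxobutyl}-4-hydroxy-3,5-dimethyl-2H-pyran-2-one (racemic diastereomer mixture) | Cc1c(O)c(C)c(CC(=O)C(OCc2ccccc2)C(O)c2cc(OCc3ccccc3)c(OC)c(OCc3ccccc3)c2)oc1=O
F12 | step 3 | 6-[3-(benzyloxy)-2-hydroxypropyl]-4-hydroxy-3,5-dimethyl-2H-pyran-2-one (racemic) | Cc1c(O)c(C)c(CC(O)COCc2ccccc2)oc1=O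
F13 | step 7 | 1-(3,5-dihydroxy-4-methoxyphenyl)-2-hydroxy-3-(2,4,6-trihydroxy-3,5-dimethylphenyl)propane-1,3-dione (racemic) | COc1c(O)cc(C(=O)C(O)C(=O)c2c(O)c(C)c(O)c(C)c2O)cc1O
A1 | alternative 1 | 5,7-bis(benzyloxy)-2-[3,5-bis(benzyloxy)-4-methoxyphenyl]-6,8-dimethyl-4H-chromen-4-one | COc1c(OCc2ccccc2)cc(-c2cc(=O)c3c(OCc4ccccc4)c(C)c(OCc4ccccc4)c(C)c3o2)cc1OCc1ccccc1
A2 | alternative 1 | 3,5-bis(benzyloxy)-2,4-dimethyl-6-(trimethylsilyl)phenyl trifluoromethanesulfonate | Cc1c(OCc2ccccc2)c(C)c(OS(=O)(=O)C(F)(F)F)c([Si](C)(C)C)c1OCc1ccccc1
A3 | alternative 1 | 3-[3,5-bis(benzyloxy)-4-methoxyphenyl]prop-2-ynoic acid | COc1c(OCc2ccccc2)cc(C#CC(=O)O)cc1OCc1ccccc1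
A4 | alternative 2 | 3-(benzyloxy)-2-[3,5-bis(benzyloxy)-4-methoxyphenyl]-5-hydroxy-6,8-dimethyl-7-(triisopropylsilyloxy)-4H-chromen-4-one | COc1c(OCc2ccccc2)cc(-c2oc3c(C)c(O[Si](C(C)C)(C(C)C)C(C)C)c(C)c(O)c3c(=O)c2OCc2ccccc2)cc1OCc1ccccc1
A5 | alternative 2 | 3-(benzyloxy)-2-[3,5-bis(benzyloxy)-4-methoxyphenyl]-6-(2-diazopropanoyl)-4H-pyran-4-one | COc1c(OCc2ccccc2)cc(-c2oc(C(=O)C(C)=[N+]=[N-])cc(=O)c2OCc2ccccc2)cc1OCc1ccccc1
A6 | alternative 2 | triisopropyl(prop-1-yn-1-yloxy)silane | CC#CO[Si](C(C)C)(C(C)C)C(C)C
A7 | alternative 3 | 3,5,7-tris(benzyloxy)-2-[3,5-bis(benzyloxy)-4-methoxyphenyl]-6,8-dimethyl-4H-chromen-4-one | COc1c(OCc2ccccc2)cc(-c2oc3c(C)c(OCc4ccccc4)c(C)c(OCc4ccccc4)c3c(=O)c2OCc2ccccc2)cc1OCc1ccccc1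
A8 | alternative 3 | 2-(benzyloxy)-1-[2,4-bis(benzyloxy)-3,5-dimethylphenyl]-3-[3,5-bis(benzyloxy)-4-methoxyphenyl]propane-1,3-dione (racemic) | COc1c(OCc2ccccc2)cc(C(=O)C(OCc2ccccc2)C(=O)c2cc(C)c(OCc3ccccc3)c(C)c2OCc2ccccc2)cc1OCc1ccccc1
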